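I decide to hand this flask over with one number, the standing ratio: the summed isomer of the product over the summed target, from 8.00 d on in both earlier runs, 3.62. It replaces two flat curves by their mean, and where both species can return to the intermediate, the field calls this thermodynamic control.

| flask | solid substrate | remark | time |
|---|---|---|---|
| dawn | 0.67 M | run made earlier |  |
| midnight | 1.5 M | run made earlier |  |
| flask | 1.0 M |  | 15 d |

| run | time / d | isomer of the product / % | target / % |
|---|---|---|---|
| dawn | 1.04 | 44.7 | 14.7 |
| dawn | 3.00 | 59.9 | 15.3 |
| dawn | 5.00 | 59.6 | 15.6 |
| dawn | 8.00 | 60.0 | 15.9 |
| dawn | 10.0 | 60.6 | 15.5 |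
| dawn | 15.0 | 59.7 | 15.7 |
| dawn | 20.0 | 60.8 | 17.4 |
| midnight | 2.50 | 52.2 | 15.0 |
| midnight | 5.00 | 58.7 | 15.1 |
| midnight | 8.00 | 58.8 | 17.2 |
| midnight | 10.0 | 59.8 | 16.6 |
| midnight | 12.0 | 58.8 | 16.3 |
| midnight | 15.0 | 61.1 | 17.4 |
| midnight | 20.0 | 59.4 | 17.0 |

(readings scatter by 1 percentage point)

- given per volume of solution although it is solid: solid substrate
- steps that have been proposed: solid substrate <-> starting material; intermediate <-> target; intermediate <-> isomer of the product; starting material -> intermediate
- at the start none of the solid substrate is in solution

- ratio of isomer of the product to target at 6.0 h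
- ratio of isomer of the product to target at 50 h
- ratio of isomer of the product to target at 15 d
- which of isomer of the product and target there is more of at 15 d

I check what the mean costs. The dawn run by itself gives 3.74, and the midnight run, at twice the loading, gives 3.53, so I allow 0.210 on it.

To whoever takes over: the flask starts as undissolved solid substrate, and at 15 d I expect the standing ratio, 3.62, with isomer of the product ahead. Leave it closed, and don't take an early sample for the end ratio, because the dawn run at 1.04 d still reads 3.04, lower than the standing ratio. At 6.0 h I expect less than that reading, and at 50 h about the midnight reading at 2.50 d, 3.48.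

The forecast gives 1.3, 3.5 and 3.6, with isomer of the product ahead, and says of the first: “This is an extrapolation, so it is very uncertain.”

The flask gives 2.39, 3.62 and 3.66, with isomer of the product ahead, 60.3% against 16.5%.

    solid substrate ⇌ starting material, rate k1*(cs1 - [starting material]) while solid is left; crystals form when [starting material] > cs1 (solubility = 0.250 M, k = 0.00747 /min)
    intermediate ⇌ target (K = 0.710, k = 0.0321 /min)
    intermediate ⇌ isomer of the product (K = 2.60, k = 0.0181 /min)
    starting material → intermediate (k = 0.00190 /min)

The two part at 6.0 h, where the forecast stands lower than the flask by a factor of 1.84. At 15 d my standing ratio, 3.62, lies close to the ratio of the flask, 3.66. For the neighbouring flask, charged with 1.7 M of solid substrate, above both earlier loadings, I carry over the same standing ratio, 3.62, at 15 d. That flask holds 60.3% isomer of the product and 16.5% target at 15 d, and its ratio is 3.66.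

The data are simulated with constants of no real substance, and the scatter is random.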